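The hydroazulene is traced back to a cis-hydrindane by deleting C9 from the seven-membered ring (ring B): the C10 oxygen next to quaternary C1 and the C8 methyl then form a tetrasubstituted C8=C10 silyl enol ether. One intramolecular Diels–Alder reaction of an achiral siloxytriene makes C1–C5 and C6–C7, closes the cyclopentanone (ring A) and the cyclohexene, and sets C1, C5 and C6 under a chiral Lewis acid. Its precursor carries a C7=C8–C10=C1 2-siloxydiene joined through C2–C3 to the C4 carbonyl of an (E)-β-(2-naphthylmethoxy) enone (C5=C6). Cyclopropanation and FeCl3 ring expansion later insert C9, after which C4, C10 and C6 are adjusted.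

Key step: step 5

Numbering and faces: C1 is the quaternary methyl carbon, C2 and C3 the ring CH2 groups, C4 the isopropyl carbinol, C5 the ring-fusion CH, C6 the aroyloxy carbon, C7 the CH2, C8 the methyl-bearing alkene carbon, C9 the alkene CH and C10 the isovaleryloxy carbon. Ring A is the five-membered ring; ring B is the six-membered ring that becomes seven-membered. α is the face carrying the C1 methyl and H5 (the convex face of the cis-fused bicycle); β is the opposite face.

Assumption: the sense of induction of the (S)-oxazaborolidinium catalyst in step 5 is taken from the usual enone-binding model; if the adduct proved to be the mirror image, the catalyst from (R)-α,α-diphenylprolinol would be used.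

Remark: the (E)-dienophile places the C6 oxygen of the adduct on the α face (cis to H5), opposite to the target, so C6 is inverted in steps 15 and 16.

Step 1
Reactants: 1 methacryloyl chloride
Product: 2 N-methoxy-N-methylmethacrylamide
Conditions: MeNH(OMe)·HCl, Et3N, CH2Cl2, 0 °C
Reagents that add atoms: N,O-dimethylhydroxylamine hydrochloride, CNOC.Cl
Why: N-acylation of the hydroxylamine by the acid chloride (Schotten–Baumann type) gives the Weinreb amide; no stereocentre is formed.

Step 2
Reactants: 2 N-methoxy-N-methylmethacrylamide; 3 isopropenylmagnesium bromide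
Product: 4 2,4-dimethylpenta-1,4-dien-3-one
Conditions: THF, −78 to 0 °C; inverse quench into cold 1 M HCl
Reagents that add atoms: none
Why: Weinreb ketone synthesis: the chelated tetrahedral magnesium adduct persists until the acidic quench, so the cross-conjugated dienone is released without over-addition, and the inverse acidic quench keeps the liberated hydroxylamine from adding to the enone.

Step 3
Reactants: 5 (E)-4-methoxybut-3-en-2-one; 6 naphthalen-2-ylmethanol
Product: 7 (E)-4-(naphthalen-2-ylmethoxy)but-3-en-2-one
Conditions: PPTS (5 mol %), toluene, 80 °C, reduced pressure (removal of MeOH)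
Reagents that add atoms: none
Why: Acid-catalysed addition–elimination (transetherification of a vinylogous ester), driven by removal of methanol, gives the thermodynamic (E)-β-alkoxy enone; the 2-naphthylmethyl ether is chosen because it resists ionisation by Lewis acids better than a p-methoxybenzyl ether and is still cleaved by DDQ.

Step 4
Reactants: 7 (E)-4-(naphthalen-2-ylmethoxy)but-3-en-2-one; 4 2,4-dimethylpenta-1,4-dien-3-one
Product: 10 (1E,6Z)-7-(tert-butyldimethylsilyloxy)-6,8-dimethyl-1-(naphthalen-2-ylmethoxy)nona-1,6,8-trien-3-one, via lithium dienolate 8 (not isolated), via lithium enolate adduct 9 (not isolated)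
Conditions: LiN(iPr)2, THF, −78 °C; slow addition of 4, −78 °C; TBSCl, DMPU, −78 to −20 °C; buffered work-up
Reagents that add atoms: tert-butyldimethylsilyl chloride, CC(C)(C)[Si](C)(C)Cl
Why: Kinetic deprotonation of the methyl ketone and Michael addition of dienolate 8 to the unsubstituted β-carbon of the non-enolisable dienone 4, through a lithium-chelated s-cis transition state, should give the Z(O)-enolate 9 regiospecifically, which is silylated on oxygen; this geometry places the tether outside the diene, and either enol ether geometry would converge on the same cis-fused adduct.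

Step 5
Reactants: 10 (1E,6Z)-7-(tert-butyldimethylsilyloxy)-6,8-dimethyl-1-(naphthalen-2-ylmethoxy)nona-1,6,8-trien-3-one
Product: 11 (1R,5S,6S)-cis-hydrindan-4-one C8=C10 tert-butyldimethylsilyl enol ether with 1-methyl, 8-methyl and 6α-(naphthalen-2-ylmethoxy) groups (core numbering)
Conditions: (S)-3,3-diphenyl-1-(2-methylphenyl)tetrahydro-1H,3H-pyrrolo[1,2-c][1,3,2]oxazaborole (20 mol %), HNTf2 (18 mol %), CH2Cl2, −78 to −20 °C
Reagents that add atoms: none
Why: The protonated oxazaborolidine binds the C4 carbonyl and lowers the LUMO of the (E)-C5=C6 enone, which adds suprafacially across the s-cis C7=C8–C10=C1 siloxydiene in a concerted, asynchronous [4+2] cycloaddition; the substituents on the two inner diene carbons (C8 methyl, C10 siloxy) favour the s-cis conformer and offset the inside methyl on C1. The closest known reactions are the intramolecular Diels–Alder reaction of 1,6,8-nonatrien-3-ones and the oxazaborolidinium-catalysed Diels–Alder reaction of enones with 2-silyloxydienes. Ring A (the cyclopentanone) closes through the C1–C5 bond in the fused (type 1) mode, the C2–C3–C4 tether linking the diene terminus to the α-carbon of the dienophile, and the six-membered ring is the cycloaddition ring itself, closed by C1–C5 and C6–C7. C1 and C5 are set cis by the transition state in which the tether carbonyl lies endo under the diene, C6 follows from the (E)-geometry of the enone (C6–O trans to C4, hence cis to H5), and the absolute configuration is set by the catalyst, which shields one face of the bound enone. The step needs the fused rather than the bridged regiochemistry; the oxygen substituents favour the bridged mode electronically (nucleophilic C1 to electrophilic C6), and a stepwise Mukaiyama–Michael reaction would deliver it. The three-atom tether cannot span the bridged transition state in a concerted process, and the bulky silyl group, the poorly ionising naphthylmethyl ether and the low temperature are meant to keep the reaction out of the ionic manifold.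

Step 6
Reactants: 11 cis-hydrindan-4-one silyl enol ether
Product: 13 C3=C4 enol triflate of 11, via potassium enolate 12 (not isolated)
Conditions: KN(SiMe3)2, THF, −78 °C; PhNTf2, −78 to 0 °C; aq NH4Cl
Reagents that add atoms: N-phenylbis(trifluoromethanesulfonimide), O=S(=O)(N(c1ccccc1)S(=O)(=O)C(F)(F)F)C(F)(F)F
Why: Kinetic enolisation takes a proton from the unhindered C3 methylene and not the ring-fusion C5–H, and O-sulfonylation of enolate 12 fixes the C3=C4 enol triflate; this removes, before the ring expansion, the only ketone that could epimerise C5 or expel the β-alkoxy group at C6.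

Step 7
Reactants: 13 C3=C4 enol triflate
Product: 14 siloxycyclopropane (CH2 bridging C8 and C10 on the α face)
Conditions: Et2Zn, CH2I2, CH2Cl2, 0 to 23 °C
Reagents that add atoms: diiodomethane, ICI
Why: Furukawa-modified Simmons–Smith cyclopropanation: the electrophilic zinc carbenoid should attack only the electron-rich C8=C10 silyl enol ether (enol triflate and naphthalene are inert), from the convex α face; both new stereocentres are erased in step 8, so the facial outcome does not matter.

Step 8
Reactants: 14 siloxycyclopropane
Product: 16 cis-hydroazula-3,8-dien-10-one 4-triflate, via β-chloro ketone 15 (not isolated)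
Conditions: FeCl3, DMF, 0 to 23 °C; aqueous work-up; NaOAc, MeOH, 40 °C
Reagents that add atoms: none
Why: Oxidative ring opening of a siloxycyclopropane: single-electron oxidation of the cyclopropoxide by trivalent iron cleaves the internal C8–C10 bond to the ring-expanded tertiary C8 radical, which takes up chlorine to give 15, and acetate-induced dehydrochlorination then gives the conjugated C8=C9–C10=O enone of the seven-membered ring B.

Step 9
Reactants: 16 cis-hydroazuladienone triflate; 17 isopropylzinc bromide
Product: 18 4-isopropyl-cis-hydroazula-3,8-dien-10-one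
Conditions: Pd(dppf)Cl2 (5 mol %), THF, 23 to 50 °C
Reagents that add atoms: none
Why: Negishi coupling: oxidative addition of the alkenyl triflate to zerovalent palladium, transmetalation and reductive elimination, with the wide-bite-angle diphosphine making reductive elimination faster than β-hydride elimination (which would give the n-propyl isomer); the organozinc halide leaves the hindered enone untouched.

Step 10
Reactants: 18 4-isopropyl-cis-hydroazula-3,8-dien-10-one
Product: 19 3α,4α-epoxide of 18
Conditions: mCPBA, NaHCO3, CH2Cl2, 0 °C
Reagents that add atoms: 3-chloroperoxybenzoic acid, OOC(=O)c1cccc(Cl)c1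
Why: Prilezhaev epoxidation should select the electron-rich trisubstituted C3=C4 alkene over the electron-poor enone alkene and approach from the convex α face, anti to the allylic C5–C6 bond, which sets the C4 oxygen α and the isopropyl group β.

Step 11
Reactants: 19 3α,4α-epoxy enone
Product: 20 3α,4α-epoxy-10α-ol
Conditions: (S)-1-methyl-3,3-diphenyltetrahydro-1H,3H-pyrrolo[1,2-c][1,3,2]oxazaborole (20 mol %), catecholborane, toluene, −78 to −20 °C; MeOH, aq NaOH
Reagents that add atoms: none
Why: Corey–Bakshi–Shibata reduction: the oxazaborolidine binds the carbonyl lone pair on the C9 side, away from quaternary C1, and the (S)-reagent then delivers hydride to the β face (1,2-reduction) to give the 10α (R) allylic alcohol; reagent control is used because the faces of C10 are flanked by CH3 and CH2 on C1 and the substrate bias cannot be foreseen.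

Step 12
Reactants: 20 3α,4α-epoxy-10α-ol
Product: 21 4α,10α-diol
Conditions: LiEt3BH, THF, 0 to 23 °C; H2O
Reagents that add atoms: none
Why: SN2 opening of the trisubstituted epoxide by hydride at the less substituted C3 leaves the C4–O bond intact, so the tertiary 4α-alcohol keeps the configuration set in step 10.

Step 13
Reactants: 21 4α,10α-diol; 22 isovaleryl chloride
Product: 23 10α-isovalerate
Conditions: pyridine, DMAP (cat.), CH2Cl2, 0 to 23 °C
Reagents that add atoms: none
Why: DMAP-catalysed O-acylation should occur only at the secondary allylic C10 hydroxyl, the tertiary C4 hydroxyl being inert, and proceeds with retention at C10.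

Step 14
Reactants: 23 10α-isovalerate
Product: 24 6α-alcohol
Conditions: DDQ, CH2Cl2/pH 7 buffer, 0 to 23 °C
Reagents that add atoms: none
Why: Oxidative cleavage of the 2-naphthylmethyl ether (hydride abstraction from the benzylic CH2, then hydrolysis of the oxocarbenium ion) frees the 6α-alcohol without breaking the C6–O bond or touching the allylic ester and the alkene.

Step 15
Reactants: 24 6α-alcohol
Product: 25 6-ketone
Conditions: Dess–Martin periodinane, NaHCO3, CH2Cl2, 0 °C; crude product used at once
Reagents that add atoms: none
Why: Dess–Martin oxidation of the secondary C6 alcohol under buffered, non-basic conditions should leave the C8=C9 alkene unconjugated, the β-hydroxy ketone intact (no retro-aldol) and C5 unepimerised; the tertiary alcohol cannot be oxidised.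

Step 16
Reactants: 25 6-ketone
Product: 26 6β-alcohol
Conditions: NaBH4, CeCl3·7H2O, MeOH, −78 °C
Reagents that add atoms: none
Why: Luche reduction at low temperature outruns enolisation, and hydride should add to C6 from the α face, anti to the neighbouring fully substituted C4 whose β-isopropyl group screens the concave face (Felkin–Anh and convex-face preferences agree, and delivery from the C4 hydroxyl would act in the same sense), giving the 6β-alcohol and thus net inversion at C6.

Step 17
Reactants: 26 6β-alcohol; 27 4-acetoxybenzoyl chloride
Product: 29 CNP0086724.1 (target), via aryl acetate 28 (not isolated)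
Conditions: Et3N, DMAP, CH2Cl2, 0 to 40 °C; then pyrrolidine, 0 °C
Reagents that add atoms: none
Why: DMAP-catalysed acylation of the only free secondary hydroxyl (C6, retention) gives 28, and the phenolic acetate, far more electrophilic than the two alkyl esters, is then cleaved selectively by aminolysis to free the phenol.

Compound list
1 | methacryloyl chloride | C=C(C)C(Cl)=O | starting material
2 | N-methoxy-N-methylmethacrylamide | C=C(C)C(=O)N(C)OC | intermediate
3 | isopropenylmagnesium bromide | C=C(C)[Mg]Br | starting material
4 | 2,4-dimethylpenta-1,4-dien-3-one | C=C(C)C(=O)C(C)=C | intermediate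
5 | (E)-4-methoxybut-3-en-2-one | CO/C=C/C(C)=O | starting material
6 | naphthalen-2-ylmethanol | OCc1ccc2ccccc2c1 | starting material
7 | (E)-4-(naphthalen-2-ylmethoxy)but-3-en-2-one | CC(=O)/C=C/OCc1ccc2ccccc2c1 | intermediate
8 | lithium (E)-4-(naphthalen-2-ylmethoxy)buta-1,3-dien-2-olate (formed in the flask) | C=C(O[Li])/C=C/OCc1ccc2ccccc2c1 | intermediate
9 | lithium (1E,6Z)-6,8-dimethyl-1-(naphthalen-2-ylmethoxy)-3-oxonona-1,6,8-trien-7-olate (formed in the flask) | C=C(C)/C(O[Li])=C(C)/CCC(=O)/C=C/OCc1ccc2ccccc2c1 | intermediate
10 | (1E,6Z)-7-(tert-butyldimethylsilyloxy)-6,8-dimethyl-1-(naphthalen-2-ylmethoxy)nona-1,6,8-trien-3-one | C=C(C)/C(O[Si](C)(C)C(C)(C)C)=C(C)/CCC(=O)/C=C/OCc1ccc2ccccc2c1 | intermediate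
11 | (1R,5S,6S)-cis-hydrindan-4-one with C8=C10 tert-butyldimethylsilyl enol ether, 1- and 8-methyl, 6α-(naphthalen-2-ylmethoxy); 1-CH3, H5 and 6-O all α (core numbering) | CC1=C(O[Si](C)(C)C(C)(C)C)[C@]2(C)CCC(=O)[C@@H]2[C@@H](OCc2ccc3ccccc3c2)C1 | intermediate
12 | potassium C3=C4 enolate of 11 (formed in the flask) | CC1=C(O[Si](C)(C)C(C)(C)C)[C@]2(C)CC=C(O[K])[C@@H]2[C@@H](OCc2ccc3ccccc3c2)C1 | intermediate
13 | C3=C4 enol triflate of 11 | CC1=C(O[Si](C)(C)C(C)(C)C)[C@]2(C)CC=C(OS(=O)(=O)C(F)(F)F)[C@@H]2[C@@H](OCc2ccc3ccccc3c2)C1 | intermediate
14 | siloxycyclopropane of 13, CH2 bridging C8 and C10 on the α face | C[C@]12C[C@@]1(O[Si](C)(C)C(C)(C)C)[C@]3(C)CC=C(OS(=O)(=O)C(F)(F)F)[C@@H]3[C@@H](OCc1ccc4ccccc4c1)C2 | intermediate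
15 | ring-expanded 8-chloro-8-methyl-10-ketone, cis-hydroazulene, both C8 epimers (formed in the flask) | CC1(Cl)CC(=O)[C@]2(C)CC=C(OS(=O)(=O)C(F)(F)F)[C@@H]2[C@@H](OCc2ccc3ccccc3c2)C1 | intermediate
16 | 1,8-dimethyl-6α-(naphthalen-2-ylmethoxy)-cis-hydroazula-3,8-dien-10-one 4-triflate | CC1=CC(=O)[C@]2(C)CC=C(OS(=O)(=O)C(F)(F)F)[C@@H]2[C@@H](OCc2ccc3ccccc3c2)C1 | intermediate
17 | isopropylzinc bromide | CC(C)[Zn]Br | starting material
18 | 4-isopropyl-1,8-dimethyl-6α-(naphthalen-2-ylmethoxy)-cis-hydroazula-3,8-dien-10-one | CC1=CC(=O)[C@]2(C)CC=C(C(C)C)[C@@H]2[C@@H](OCc2ccc3ccccc3c2)C1 | intermediate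
19 | 3α,4α-epoxide of 18 (4-isopropyl β) | CC1=CC(=O)[C@]2(C)C[C@H]3O[C@@]3(C(C)C)[C@@H]2[C@@H](OCc2ccc3ccccc3c2)C1 | intermediate
20 | 3α,4α-epoxy-10α-ol (C8=C9 alkene, 6α-naphthylmethoxy) | CC1=C[C@@H](O)[C@]2(C)C[C@H]3O[C@@]3(C(C)C)[C@@H]2[C@@H](OCc2ccc3ccccc3c2)C1 | intermediate
21 | 4α,10α-diol (4β-isopropyl, 6α-naphthylmethoxy) | CC1=C[C@@H](O)[C@]2(C)CC[C@](O)(C(C)C)[C@@H]2[C@@H](OCc2ccc3ccccc3c2)C1 | intermediate
22 | isovaleryl chloride (3-methylbutanoyl chloride) | CC(C)CC(Cl)=O | starting material
23 | 10α-isovalerate of 21 | CC1=C[C@@H](OC(=O)CC(C)C)[C@]2(C)CC[C@](O)(C(C)C)[C@@H]2[C@@H](OCc2ccc3ccccc3c2)C1 | intermediate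
24 | 6α-alcohol (4α-OH, 10α-isovalerate) | CC1=C[C@@H](OC(=O)CC(C)C)[C@]2(C)CC[C@](O)(C(C)C)[C@@H]2[C@@H](O)C1 | intermediate
25 | 6-ketone (4α-OH, 10α-isovalerate) | CC1=C[C@@H](OC(=O)CC(C)C)[C@]2(C)CC[C@](O)(C(C)C)[C@@H]2C(=O)C1 | intermediate
26 | 6β-alcohol (4α-OH, 10α-isovalerate) | CC1=C[C@@H](OC(=O)CC(C)C)[C@]2(C)CC[C@](O)(C(C)C)[C@@H]2[C@H](O)C1 | intermediate
27 | 4-acetoxybenzoyl chloride | CC(=O)Oc1ccc(cc1)C(Cl)=O | starting material
28 | 6β-(4-acetoxybenzoate) of 26 (formed in the flask) | CC1=C[C@@H](OC(=O)CC(C)C)[C@]2(C)CC[C@](O)(C(C)C)[C@@H]2[C@H](OC(=O)c2ccc(OC(C)=O)cc2)C1 | intermediate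
29 | CNP0086724.1; (1R,4S,5S,6R,10R) in core numbering: 4α-hydroxy-4β-isopropyl-1,8-dimethyl-10α-(3-methylbutanoyloxy)-cis-hydroazul-8-en-6β-yl 4-hydroxybenzoate | CC1=C[C@@H](OC(=O)CC(C)C)[C@]2(C)CC[C@](O)(C(C)C)[C@@H]2[C@H](OC(=O)c2ccc(O)cc2)C1 | target

Total step count: 17.
Longest linear sequence: 16 steps (1 → 2 → 4 → 10 → 11 → 13 → 14 → 16 → 18 → 19 → 20 → 21 → 23 → 24 → 25 → 26 → 29); step 3 is the only step on the side branch.

Steps most likely to fail

Step 5. The cycloaddition may not start at temperatures the silyl enol ether tolerates, because the tether forces the electronically mismatched orientation and C1 carries an inside methyl. The acid catalyst may instead cause desilylation or stepwise Michael chemistry towards bridged isomers, or face discrimination may be weak. The fallback sets out from 10 and runs the cycloaddition thermally without Lewis acid (toluene, BHT, base-washed sealed tube, about 180 °C), where only the concerted fused pathway is open. This would give the racemic cis-adduct, that is 11 together with its mirror image ent-11 F1. The enantiomers are separated by preparative chromatography on a chiral stationary phase, and the route is rejoined at 11.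

Step 4. The dienolate may add to the carbonyl instead of the β-carbon, the dienone may oligomerise, or enolate 9 may cyclise onto its own vinylogous ester with loss of the naphthylmethoxide before it is silylated. The fallback sets out from 4 and uses a donor that carries no internal acceptor. The lithium enolate of N-methoxy-N-methylacetamide is added to 4 and the adduct is silylated in the flask (TBSCl, DMPU) to the Weinreb amide siloxydiene F2. Ethynylmagnesium bromide converts this into the ynone F3. PMe3-catalysed conjugate addition of alcohol 6 to the ynone (E-selective oxa-Michael addition) then builds the β-alkoxy enone last and rejoins the route at 10.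

Step 11. Hydride delivery to C10 may show poor or reversed facial selectivity if the catalyst works against the concave/convex bias of the bicycle, and the hindered carbonyl may react slowly. The fallback sets out from 19 and reduces the enone under Luche conditions (NaBH4, CeCl3·7H2O, MeOH), accepting the 10β-alcohol F4 that convex-face attack would give. The epoxide is opened with LiEt3BH to the 4α,10β-diol F5. The isovalerate is then introduced with inversion by Mitsunobu esterification (isovaleric acid, PPh3, DIAD), and the route is rejoined at 23.

Further compounds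
F1 | step 5 | ent-11, the (1S,5R,6R) mirror image of the cycloadduct | CC1=C(O[Si](C)(C)C(C)(C)C)[C@@]2(C)CCC(=O)[C@H]2[C@H](OCc2ccc3ccccc3c2)C1
F2 | step 4 | (4Z)-5-(tert-butyldimethylsilyloxy)-N-methoxy-N,4,6-trimethylhepta-4,6-dienamide | C=C(C)/C(O[Si](C)(C)C(C)(C)C)=C(C)/CCC(=O)N(C)OC
F3 | step 4 | (6Z)-7-(tert-butyldimethylsilyloxy)-6,8-dimethylnona-6,8-dien-1-yn-3-one | C=C(C)/C(O[Si](C)(C)C(C)(C)C)=C(C)/CCC(=O)C#C
F4 | step 11 | 3α,4α-epoxy-10β-ol (10-epimer of 20) | CC1=C[C@H](O)[C@]2(C)C[C@H]3O[C@@]3(C(C)C)[C@@H]2[C@@H](OCc2ccc3ccccc3c2)C1
F5 | step 11 | 4α,10β-diol (10-epimer of 21) | CC1=C[C@H](O)[C@]2(C)CC[C@](O)(C(C)C)[C@@H]2[C@@H](OCc2ccc3ccccc3c2)C1
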